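Ring A of the chroman-4-one is hexasubstituted: oxygen on C5, C7 and C8a alternates with carbon on C4a, C6 and C8. The route builds this ring de novo by cutting C7–C8, C8a–C4a and C6–C7. A thermal cyclobutenone–ynol ether benzannulation joins racemic 3-ethoxy-4-prenylcyclobut-2-enone to an enantiopure silyloxyalkyne that already carries the (R)-hexanoate arm. In one operation it closes ring A and delivers three differently masked oxygens (free C7 phenol, C8a silyl ether, C5 ethyl ether), prenyl on C6, the finished side chain on C8 and C4a as the only open carbon. C4a is then formylated, turned into the tigloyl ketone and closed to the (2S,3S)-chromanone.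

Key step: step 7

Remark: ring positions (O1, C2–C4, C4a, C5–C8, C8a) follow the chroman-4-one numbering of the target throughout.
Assumption: the facial sense of the alkaloid-catalysed ring closure follows that of related 2-hydroxyaryl tigloyl ketones, for which quinine gives the (2R)-chromanone, so quinidine is assigned to the (2S) series.

Step 1
Reactants: 1 5-methylhex-4-enoic acid
Product: 2 5-methylhex-4-enoyl chloride
Conditions: (COCl)2, DMF (cat.), CH2Cl2, 0 °C → rt
Reagents that add atoms: oxalyl chloride, ClC(=O)C(=O)Cl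
Why: Acid chloride formation through the Vilsmeier-type chloroiminium catalyst is mild and anhydrous, so the trisubstituted alkene should survive and the volatile by-products leave a crude chloride ready for use.

Step 2
Reactants: 2 5-methylhex-4-enoyl chloride; 3 ethoxyacetylene
Product: 5 3-ethoxy-4-(3-methylbut-2-en-1-yl)cyclobut-2-en-1-one (racemic), via prenylketene 4 (not isolated)
Conditions: Et3N, excess 3, Et2O, 0 °C → rt, slow addition of 2
Reagents that add atoms: none
Why: Dehydrochlorination gives the aldoketene 4, and in the ketene–alkyne [2+2] cycloaddition the nucleophilic terminal carbon of the ynol ether bonds to the ketene carbonyl carbon, which places ethoxy on C3 and the prenyl-bearing carbon on C4 of the cyclobutenone (slow addition into excess alkyne suppresses ketene dimerisation).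

Step 3
Reactants: 6 (S)-4-benzyloxazolidin-2-one; 7 pentanoyl chloride
Product: 9 (S)-4-benzyl-3-pentanoyloxazolidin-2-one, via lithium oxazolidinide 8 (not isolated)
Conditions: n-BuLi, THF, −78 °C; then 7, −78 → 0 °C
Reagents that add atoms: none
Why: N-acylation of the lithiated carbamate nitrogen with an acid chloride is the standard preparation of Evans imides.

Step 4
Reactants: 9 (S)-4-benzyl-3-pentanoyloxazolidin-2-one; 10 tert-butyl bromoacetate
Product: 12 tert-butyl (3R)-3-{[(4S)-4-benzyl-2-oxo-1,3-oxazolidin-3-yl]carbonyl}hexanoate, via sodium enolate 11 (not isolated)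
Conditions: NaN(SiMe3)2, THF, −78 °C; then 10, −78 → −40 °C
Reagents that add atoms: none
Why: Evans asymmetric alkylation: the chelated (Z)-enolate 11 is alkylated by the reactive α-bromo ester on the face away from the benzyl group, which sets the (R) centre that becomes the benzylic carbon on C8.

Step 5
Reactants: 12 tert-butyl (3R)-3-{[(4S)-4-benzyl-2-oxo-1,3-oxazolidin-3-yl]carbonyl}hexanoate
Product: 13 4-tert-butyl 1-methyl (2R)-2-propylbutanedioate
Conditions: MeMgBr, MeOH, CH2Cl2, 0 °C
Reagents that add atoms: methanol, CO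
Why: Transesterification with methoxymagnesium bromide attacks only the activated exocyclic imide carbonyl, so the auxiliary 6 is released for recovery, the hindered tert-butyl ester stays and the weakly basic magnesium alkoxide should not epimerise the α-centre.

Step 6
Reactants: 13 4-tert-butyl 1-methyl (2R)-2-propylbutanedioate
Product: 15 tert-butyl (3R)-3-({[tri(propan-2-yl)silyl]oxy}ethynyl)hexanoate, via lithium ynolate 14 (not isolated)
Conditions: CH2Br2, lithium 2,2,6,6-tetramethylpiperidide, THF, −78 °C; LiN(SiMe3)2; n-BuLi, −78 °C → rt; i-Pr3SiCl, −78 → 0 °C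
Reagents that add atoms: dibromomethane, BrCBr; triisopropylsilyl chloride, CC(C)[Si](Cl)(C(C)C)C(C)C
Why: Kowalski ester homologation stopped at the ynolate: LiCHBr2 adds to the methyl ester but not to the hindered tert-butyl ester, the silylamide then holds the tert-butyl ester as its inert enolate while bromine–lithium exchange triggers the 1,2-shift of the stereogenic carbon (with retention) to ynolate 14, and the bulky silyl chloride caps the ynolate oxygen but not the ester enolate, which returns to the ester on aqueous work-up.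

Step 7
Reactants: 5 3-ethoxy-4-(3-methylbut-2-en-1-yl)cyclobut-2-en-1-one; 15 tert-butyl (3R)-3-({[tri(propan-2-yl)silyl]oxy}ethynyl)hexanoate
Product: 20 tert-butyl (3R)-3-[4-ethoxy-2-hydroxy-3-(3-methylbut-2-en-1-yl)-6-{[tri(propan-2-yl)silyl]oxy}phenyl]hexanoate, via vinylketene 16 (not isolated), via vinylcyclobutenone 17 (not isolated), via dienylketene 18 (not isolated), via cyclohexadienone 19 (not isolated)
Conditions: PhMe, 80 °C then 110 °C
Reagents that add atoms: none
Why: Heating opens 5 by conrotatory four-electron electrocyclic ring opening to vinylketene 16, whose ketene C=C adds the ynol ether in a [2+2] cycloaddition to give vinylcyclobutenone 17 (new bonds C7–C8 and C8a–C4a); a second four-electron opening gives dienylketene 18. Ring A is then closed by a thermal disrotatory six-electron electrocyclisation of 18 that re-forms C6–C7 (cyclohexadienone 19), and enolisation gives phenol 20. The closest known reaction is the Danheiser benzannulation of cyclobutenones with silyloxyalkynes to resorcinol monosilyl ethers; the 3-alkoxy (vinylogous ester) cyclobutenone is the less tested partner and may need the upper temperature. No stereocentre is created, since the sp3 ring carbons of 5, 17 and 19 all end as planar arene carbons, and the (R) centre, which is neither acidic nor part of the pericyclic array, is carried through unchanged. The one selectivity required is the regiochemistry of the [2+2] step, and it is secured by polarity: the electron-rich alkyne carbon that bears the side chain bonds to the electrophilic ketene carbonyl carbon, the oxygen-bearing carbon to the ketene α-carbon. Hydrogen on C2, ethoxy on C3 and prenyl plus one hydrogen on C4 of 5 therefore map on to C4a–H, C5–OEt and C6–prenyl, while the ketene oxygen appears as the free C7 hydroxyl and the alkyne oxygen as the C8a silyl ether.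

Step 8
Reactants: 20 tert-butyl (3R)-3-[4-ethoxy-2-hydroxy-3-(3-methylbut-2-en-1-yl)-6-{[tri(propan-2-yl)silyl]oxy}phenyl]hexanoate
Product: 21 tert-butyl (3R)-3-[4-ethoxy-2,6-dihydroxy-3-(3-methylbut-2-en-1-yl)phenyl]hexanoate
Conditions: Bu4NF, AcOH, THF, 0 °C
Reagents that add atoms: none
Why: Fluoride-induced cleavage of the aryl silyl ether frees the C8a hydroxyl, and the acetic acid buffer keeps both phenols protonated so that neither closes on to the tert-butyl ester.

Step 9
Reactants: 21 tert-butyl (3R)-3-[4-ethoxy-2,6-dihydroxy-3-(3-methylbut-2-en-1-yl)phenyl]hexanoate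
Product: 22 tert-butyl (3R)-3-[4-ethoxy-3-formyl-2,6-dihydroxy-5-(3-methylbut-2-en-1-yl)phenyl]hexanoate
Conditions: MgCl2, Et3N, (CH2O)n, THF, reflux
Reagents that add atoms: formaldehyde (as paraformaldehyde), C=O
Why: Magnesium-phenoxide-directed ortho-formylation (Casnati–Skattebøl reaction) puts the formyl group only ortho to a free hydroxyl, C4a is the single unsubstituted ring carbon, and the amine-buffered medium contains no acid that could attack the prenyl group or the tert-butyl ester.

Step 10
Reactants: 22 tert-butyl (3R)-3-[4-ethoxy-3-formyl-2,6-dihydroxy-5-(3-methylbut-2-en-1-yl)phenyl]hexanoate; 23 but-2-yne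
Product: 24 tert-butyl (3R)-3-{4-ethoxy-2,6-dihydroxy-3-[(2E)-2-methylbut-2-enoyl]-5-(3-methylbut-2-en-1-yl)phenyl}hexanoate
Conditions: [RhCl(cod)]2 (cat.), 1,1'-bis(diphenylphosphino)ferrocene, Na2CO3 (cat.), PhMe, 80 °C, sealed tube
Reagents that add atoms: none
Why: Chelation-assisted rhodium-catalysed alkyne hydroacylation by a salicylaldehyde: the C8a phenoxide anchors the acyl rhodium hydride, which adds syn across the symmetrical alkyne to give the (E)-2-methylbut-2-enoyl (tigloyl) ketone without any Lewis or Brønsted acid, while the trisubstituted prenyl alkene is too hindered to insert.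

Step 11
Reactants: 24 tert-butyl (3R)-3-{4-ethoxy-2,6-dihydroxy-3-[(2E)-2-methylbut-2-enoyl]-5-(3-methylbut-2-en-1-yl)phenyl}hexanoate
Product: 25 tert-butyl (3R)-3-[(2S,3R)-5-ethoxy-7-hydroxy-2,3-dimethyl-6-(3-methylbut-2-en-1-yl)-4-oxo-3,4-dihydro-2H-chromen-8-yl]hexanoate
Conditions: quinidine (cat.), PhCl, rt
Reagents that add atoms: none
Why: Cinchona-alkaloid-catalysed intramolecular oxa-Michael addition: the quinuclidine nitrogen activates the C8a hydroxyl within a chiral ion pair and delivers it to one face of the tigloyl β-carbon to set C2 as (S), kinetic protonation of the enol gives the cis (3R) methyl group, the C5 ethyl ether leaves O8a as the only oxygen able to close the ring, and any C2 epimer would be a diastereomer (remote (R) centre) removable by chromatography.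

Step 12
Reactants: 25 tert-butyl (3R)-3-[(2S,3R)-5-ethoxy-7-hydroxy-2,3-dimethyl-6-(3-methylbut-2-en-1-yl)-4-oxo-3,4-dihydro-2H-chromen-8-yl]hexanoate
Product: 26 tert-butyl (3R)-3-[(2S,3S)-5-ethoxy-7-hydroxy-2,3-dimethyl-6-(3-methylbut-2-en-1-yl)-4-oxo-3,4-dihydro-2H-chromen-8-yl]hexanoate
Conditions: MgI2, Et3N, CH2Cl2, rt
Reagents that add atoms: none
Why: Soft enolisation of the magnesium-chelated ketone epimerises only C3, and the equilibrium should favour the trans isomer with both methyl groups equatorial, C2 being untouched as long as the chelated enolate does not expel O1 (residual cis isomer is separated and resubmitted).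

Step 13
Reactants: 26 tert-butyl (3R)-3-[(2S,3S)-5-ethoxy-7-hydroxy-2,3-dimethyl-6-(3-methylbut-2-en-1-yl)-4-oxo-3,4-dihydro-2H-chromen-8-yl]hexanoate
Product: 27 (3R)-3-[(2S,3S)-5,7-dihydroxy-2,3-dimethyl-6-(3-methylbut-2-en-1-yl)-4-oxo-3,4-dihydro-2H-chromen-8-yl]hexanoic acid
Conditions: BCl3, 2,6-di-tert-butyl-4-methylpyridine, CH2Cl2, −78 → −20 °C; aq. NaHCO3, then pH 4
Reagents that add atoms: none
Why: Chelation-controlled ether cleavage: BCl3 bound between the C4 carbonyl and O5 removes the peri ethyl group as chloroethane and also cleaves the tert-butyl ester as tert-butyl chloride, while the hindered pyridine, which does not bind boron, traps the HCl that would otherwise hydrochlorinate or cyclise the prenyl group.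

Step 14
Reactants: 27 (3R)-3-[(2S,3S)-5,7-dihydroxy-2,3-dimethyl-6-(3-methylbut-2-en-1-yl)-4-oxo-3,4-dihydro-2H-chromen-8-yl]hexanoic acid
Product: 28 methyl (3R)-3-[(2S,3S)-5,7-dihydroxy-2,3-dimethyl-6-(3-methylbut-2-en-1-yl)-4-oxo-3,4-dihydro-2H-chromen-8-yl]hexanoate (target)
Conditions: EDC·HCl, DMAP, MeOH, CH2Cl2, 0 °C → rt
Reagents that add atoms: methanol, CO
Why: Steglich esterification delivers the methyl group as the nucleophile methanol, so the phenols cannot be O-methylated, no acid reaches the prenyl group, and any transient acylation of a phenol gives an activated aryl ester that the same DMAP–methanol medium should convert into the same methyl ester.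

Compound list
1 | 5-methylhex-4-enoic acid | CC(C)=CCCC(=O)O | starting material
2 | 5-methylhex-4-enoyl chloride | CC(C)=CCCC(=O)Cl | intermediate
3 | ethoxyacetylene (ethoxyethyne) | CCOC#C | starting material
4 | prenylketene (5-methylhexa-1,4-dien-1-one), formed in the flask | O=C=CCC=C(C)C | intermediate
5 | 3-ethoxy-4-(3-methylbut-2-en-1-yl)cyclobut-2-en-1-one, racemic at C4 | CCOC1=CC(=O)C1CC=C(C)C | intermediate
6 | (S)-4-benzyloxazolidin-2-one | O=C1N[C@@H](Cc2ccccc2)CO1 | starting material
7 | pentanoyl chloride | CCCCC(=O)Cl | starting material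
8 | N-lithio (S)-4-benzyloxazolidin-2-one, formed in the flask | [Li+].O=C1[N-][C@@H](Cc2ccccc2)CO1 | intermediate
9 | (S)-4-benzyl-3-pentanoyloxazolidin-2-one | CCCCC(=O)N1[C@@H](Cc2ccccc2)COC1=O | intermediate
10 | tert-butyl bromoacetate | CC(C)(C)OC(=O)CBr | starting material
11 | sodium (Z)-enolate of 9, formed in the flask | [Na+].CCC/C=C(\[O-])N1[C@@H](Cc2ccccc2)COC1=O | intermediate
12 | tert-butyl (3R)-3-{[(4S)-4-benzyl-2-oxo-1,3-oxazolidin-3-yl]carbonyl}hexanoate | CCC[C@H](CC(=O)OC(C)(C)C)C(=O)N1[C@@H](Cc2ccccc2)COC1=O | intermediate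
13 | 4-tert-butyl 1-methyl (2R)-2-propylbutanedioate | CCC[C@H](CC(=O)OC(C)(C)C)C(=O)OC | intermediate
14 | dilithium species formed in the flask: the (R)-ynolate with the tert-butyl ester held as its lithium enolate | [Li+].[Li+].CCC[C@H](C=C([O-])OC(C)(C)C)C#C[O-] | intermediate
15 | tert-butyl (3R)-3-({[tri(propan-2-yl)silyl]oxy}ethynyl)hexanoate | CCC[C@H](CC(=O)OC(C)(C)C)C#CO[Si](C(C)C)(C(C)C)C(C)C | intermediate
16 | vinylketene 3-ethoxy-7-methylocta-1,3,6-trien-1-one (geometry of the 3,4-alkene not relevant), formed in the flask | O=C=CC(OCC)=CCC=C(C)C | intermediate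
17 | tert-butyl (3R)-3-[3-(1-ethoxy-5-methylhexa-1,4-dien-1-yl)-4-oxo-2-{[tri(propan-2-yl)silyl]oxy}cyclobut-1-en-1-yl]hexanoate, ring sp3 carbon unassigned, formed in the flask | CCC[C@H](CC(=O)OC(C)(C)C)C1=C(O[Si](C(C)C)(C(C)C)C(C)C)C(C(OCC)=CCC=C(C)C)C1=O | intermediate
18 | dienylketene O=C=C(R)–C(OSi)=CH–C(OEt)=CH–CH2CH=CMe2, R being the (R)-1-(tert-butoxycarbonyl)pentan-2-yl arm and Si triisopropylsilyl, formed in the flask | CCC[C@H](CC(=O)OC(C)(C)C)C(=C=O)C(O[Si](C(C)C)(C(C)C)C(C)C)=CC(OCC)=CCC=C(C)C | intermediate
19 | tert-butyl (3R)-3-[4-ethoxy-5-(3-methylbut-2-en-1-yl)-6-oxo-2-{[tri(propan-2-yl)silyl]oxy}cyclohexa-1,3-dien-1-yl]hexanoate, ring sp3 carbon unassigned, formed in the flask | CCC[C@H](CC(=O)OC(C)(C)C)C1=C(O[Si](C(C)C)(C(C)C)C(C)C)C=C(OCC)C(CC=C(C)C)C1=O | intermediate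
20 | tert-butyl (3R)-3-[4-ethoxy-2-hydroxy-3-(3-methylbut-2-en-1-yl)-6-{[tri(propan-2-yl)silyl]oxy}phenyl]hexanoate | CCC[C@H](CC(=O)OC(C)(C)C)c1c(O)c(CC=C(C)C)c(OCC)cc1O[Si](C(C)C)(C(C)C)C(C)C | intermediate
21 | tert-butyl (3R)-3-[4-ethoxy-2,6-dihydroxy-3-(3-methylbut-2-en-1-yl)phenyl]hexanoate | CCC[C@H](CC(=O)OC(C)(C)C)c1c(O)c(CC=C(C)C)c(OCC)cc1O | intermediate
22 | tert-butyl (3R)-3-[4-ethoxy-3-formyl-2,6-dihydroxy-5-(3-methylbut-2-en-1-yl)phenyl]hexanoate | CCC[C@H](CC(=O)OC(C)(C)C)c1c(O)c(CC=C(C)C)c(OCC)c(C=O)c1O | intermediate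
23 | but-2-yne | CC#CC | starting material
24 | tert-butyl (3R)-3-{4-ethoxy-2,6-dihydroxy-3-[(2E)-2-methylbut-2-enoyl]-5-(3-methylbut-2-en-1-yl)phenyl}hexanoate | CCC[C@H](CC(=O)OC(C)(C)C)c1c(O)c(CC=C(C)C)c(OCC)c(C(=O)/C(C)=C/C)c1O | intermediate
25 | tert-butyl (3R)-3-[(2S,3R)-5-ethoxy-7-hydroxy-2,3-dimethyl-6-(3-methylbut-2-en-1-yl)-4-oxo-3,4-dihydro-2H-chromen-8-yl]hexanoate (cis) | CCC[C@H](CC(=O)OC(C)(C)C)c1c(O)c(CC=C(C)C)c(OCC)c2c1O[C@@H](C)[C@@H](C)C2=O | intermediate
26 | tert-butyl (3R)-3-[(2S,3S)-5-ethoxy-7-hydroxy-2,3-dimethyl-6-(3-methylbut-2-en-1-yl)-4-oxo-3,4-dihydro-2H-chromen-8-yl]hexanoate (trans) | CCC[C@H](CC(=O)OC(C)(C)C)c1c(O)c(CC=C(C)C)c(OCC)c2c1O[C@@H](C)[C@H](C)C2=O | intermediate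
27 | (3R)-3-[(2S,3S)-5,7-dihydroxy-2,3-dimethyl-6-(3-methylbut-2-en-1-yl)-4-oxo-3,4-dihydro-2H-chromen-8-yl]hexanoic acid | CCC[C@H](CC(=O)O)c1c(O)c(CC=C(C)C)c(O)c2c1O[C@@H](C)[C@H](C)C2=O | intermediate
28 | methyl (3R)-3-[(2S,3S)-5,7-dihydroxy-2,3-dimethyl-6-(3-methylbut-2-en-1-yl)-4-oxo-3,4-dihydro-2H-chromen-8-yl]hexanoate | CCC[C@H](CC(=O)OC)c1c(O)c(CC=C(C)C)c(O)c2c1O[C@@H](C)[C@H](C)C2=O | target

Total step count: 14.
Longest linear sequence: 12 steps (steps 3 to 14, from auxiliary 6); the cyclobutenone branch (steps 1 and 2) joins at step 7.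

Steps most likely to fail

Step 7 (benzannulation). The cyclobutenone is a vinylogous ester, so the first electrocyclic opening may be slow, and the vinylketene may be lost to self-condensation before the alkyne captures it. The fallback sets out from acid chloride 2 and comes back to the route at vinylketene 16, and so at 20. Crossed Claisen acylation of the lithium enolate of ethyl acetate with 2 should give ethyl 7-methyl-3-oxooct-6-enoate F1. Triethyl orthoformate and catalytic acid in ethanol convert this into ethyl (2E)-3-ethoxy-7-methylocta-2,6-dienoate F2. Saponification gives (2E)-3-ethoxy-7-methylocta-2,6-dienoic acid F3, and oxalyl chloride gives (2E)-3-ethoxy-7-methylocta-2,6-dienoyl chloride F4. Triethylamine then removes HCl across C2–C4 of F4 (1,4-dehydrochlorination) in the presence of alkyne 15 at room temperature, which generates 16 without any ring opening. Its [2+2] adduct 17 is heated on to 20 as in the main route.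

Step 6 (ynolate formation). If enolate protection of the tert-butyl ester is incomplete, the organolithium may attack or alkylate the ester-bearing arm, or the carbenoid may add to both esters. The fallback sets out from diester 13 and comes back at alkyne 15. i-Bu2AlH at −78 °C reduces only the methyl ester to tert-butyl (3R)-3-formylhexanoate F5, which is used cold and crude. The Ohira–Bestmann reagent (K2CO3, MeOH, 0 °C) gives tert-butyl (3R)-3-ethynylhexanoate F6. Deprotonation with LiN(SiMe3)2 alone, oxidation of the acetylide with lithium tert-butylperoxide to the same ynolate 14, and silylation with i-Pr3SiCl then give 15. No alkyllithium and no carbenoid are present at any point.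

Step 13 (de-ethylation and ester cleavage). HCl or the boron halide may hydrochlorinate the prenyl double bond or drive its cyclisation on to a neighbouring phenol oxygen. The fallback sets out from 26 and comes back at acid 27. Me3SiOTf and 2,6-lutidine (CH2Cl2, 0 °C) convert the tert-butyl ester into the silyl ester with loss of isobutene and silylate the C7 phenol. This gives the aprotic trimethylsilyl (3R)-3-[(2S,3S)-5-ethoxy-2,3-dimethyl-6-(3-methylbut-2-en-1-yl)-4-oxo-7-(trimethylsilyloxy)-3,4-dihydro-2H-chromen-8-yl]hexanoate F7. MgI2 in ether–toluene then removes the chelated ethyl group as iodoethane by iodide attack inside the magnesium chelate. Methanolic work-up strips both silyl groups to give 27, with no boron halide and no free HCl involved.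

Further compounds
F1 | step 7 | ethyl 7-methyl-3-oxooct-6-enoate | CCOC(=O)CC(=O)CCC=C(C)C
F2 | step 7 | ethyl (2E)-3-ethoxy-7-methylocta-2,6-dienoate | CCOC(=O)/C=C(/OCC)CCC=C(C)C
F3 | step 7 | (2E)-3-ethoxy-7-methylocta-2,6-dienoic acid | OC(=O)/C=C(/OCC)CCC=C(C)C
F4 | step 7 | (2E)-3-ethoxy-7-methylocta-2,6-dienoyl chloride | ClC(=O)/C=C(/OCC)CCC=C(C)C
F5 | step 6 | tert-butyl (3R)-3-formylhexanoate | CCC[C@H](CC(=O)OC(C)(C)C)C=O
F6 | step 6 | tert-butyl (3R)-3-ethynylhexanoate | CCC[C@H](CC(=O)OC(C)(C)C)C#C
F7 | step 13 | trimethylsilyl (3R)-3-[(2S,3S)-5-ethoxy-2,3-dimethyl-6-(3-methylbut-2-en-1-yl)-4-oxo-7-(trimethylsilyloxy)-3,4-dihydro-2H-chromen-8-yl]hexanoate | CCC[C@H](CC(=O)O[Si](C)(C)C)c1c(O[Si](C)(C)C)c(CC=C(C)C)c(OCC)c2c1O[C@@H](C)[C@H](C)C2=O
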